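**Retrosynthetic overview**

1. The strategy rests on where the interflavone bond sits: C3 of unit 1 is the alpha carbon of pyranone ring C and the direct neighbour of C2, the carbon of the O1–C2 enol ether bond; its partner is C8'' on ring A of unit 2.
2. Last disconnection: the six O–CH3 bonds, leading back to 3,8''-biapigenin hexamethyl ether 10.
3. Key disconnection: C3–C8'' together with O1–C2 of unit 1, leading back to o-hydroxyaryl ynone 5 (both bonds fall on its two alkyne carbons) and 8-iodoflavone 7.
4. Iodide 7 is traced to the same ynone 5 through flavone 6 (ring closure, then C8 iodination); 5 comes from aldehyde 1 and alkyne 2 through carbinol 4.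
5. Ring order: rings A and B of both units are bought; ring C of unit 2 closes in step 3; ring C of unit 1 closes last, in step 5, as the two halves are joined.

Key step: step 5

Remark: 3,8'-biapigenin is taken as the C3–C8'' linked dimer drawn in the SMILES. It has no stereocentre and the biaryl axis is not assigned, so no configuration has to be controlled.

**Route**

Step 1
Reactants: 1 2-hydroxy-4,6-dimethoxybenzaldehyde; 2 4-ethynylanisole
Product: 4 rac-1-(2-hydroxy-4,6-dimethoxyphenyl)-3-(4-methoxyphenyl)prop-2-yn-1-ol, via lithium (4-methoxyphenyl)acetylide 3 (not isolated)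
Conditions: 2 (3.0 equiv), n-BuLi (2.9 equiv), THF, −78 °C; then 1, −78 to −20 °C; sat. aq NH4Cl, −20 °C; crude product used at once
Reagents that add atoms: none
Why: 1,2-addition of a lithium acetylide to an aldehyde, in which one equivalent of 3 deprotonates the phenol and a further equivalent adds to the carbonyl of the lithium phenoxide aldehyde to give the carbinol as a racemate (its stereocentre is erased in step 2), with the cold buffered quench and immediate use limiting ionization of the electron-rich o-hydroxybenzylic alcohol.

Step 2
Reactants: 4 rac-1-(2-hydroxy-4,6-dimethoxyphenyl)-3-(4-methoxyphenyl)prop-2-yn-1-ol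
Product: 5 1-(2-hydroxy-4,6-dimethoxyphenyl)-3-(4-methoxyphenyl)prop-2-yn-1-one
Conditions: activated MnO2 (15 equiv), CH2Cl2, 0 °C to rt
Reagents that add atoms: none
Why: activated MnO2 oxidizes benzylic and propargylic alcohols selectively under neutral heterogeneous conditions, so the labile carbinol meets neither acid nor base and the hydrogen-bonded o-hydroxyaryl ynone should be obtained without premature ring closure.

Step 3
Reactants: 5 1-(2-hydroxy-4,6-dimethoxyphenyl)-3-(4-methoxyphenyl)prop-2-yn-1-one
Product: 6 5,7-dimethoxy-2-(4-methoxyphenyl)-4H-chromen-4-one (5,7,4'-trimethoxyflavone)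
Conditions: TfOH (20 mol %), CH2Cl2, 0 °C to rt
Reagents that add atoms: none
Why: Brønsted-acid-promoted 6-endo-dig cycloisomerization (intramolecular oxa-Michael addition) of an o-hydroxyaryl ynone, in which protonation of the carbonyl makes the beta alkyne carbon electrophilic and the phenol oxygen closes pyranone ring C of unit 2, the acid avoiding the 5-exo aurone pathway seen with strong bases.

Step 4
Reactants: 6 5,7-dimethoxy-2-(4-methoxyphenyl)-4H-chromen-4-one
Product: 7 8-iodo-5,7-dimethoxy-2-(4-methoxyphenyl)-4H-chromen-4-one (8-iodo-5,7,4'-trimethoxyflavone)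
Conditions: N-iodosuccinimide (1.1 equiv), CF3CO2H (cat.), MeCN, rt, dark
Reagents that add atoms: N-iodosuccinimide, O=C1CCC(=O)N1I
Why: electrophilic aromatic iodination, for which C8 (ortho to the 7-methoxy group and the ring oxygen, para to the 5-methoxy group) is the most nucleophilic site of a 5,7-dialkoxyflavone whose 5-oxygen is alkylated, so the 8-iodide should form in preference to the 6-iodide while C3 and ring B stay untouched.

Step 5
Reactants: 5 1-(2-hydroxy-4,6-dimethoxyphenyl)-3-(4-methoxyphenyl)prop-2-yn-1-one; 7 8-iodo-5,7-dimethoxy-2-(4-methoxyphenyl)-4H-chromen-4-one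
Product: 10 3,8''-biapigenin hexamethyl ether, via arylpalladium iodide SPhos complex 8 (not isolated), via diorganopalladium SPhos complex 9 (not isolated)
Conditions: 7 (1.0 equiv), Pd2(dba)3 (5 mol %), SPhos (2-dicyclohexylphosphino-2',6'-dimethoxybiphenyl, 12 mol %), K3PO4 (2 equiv), 1,4-dioxane, 90 °C; 5 (1.5 equiv) in 1,4-dioxane added by syringe pump over 6 h
Reagents that add atoms: none
Why: Proposed new method: zerovalent palladium inserts into the C8–I bond of 7 to give arylpalladium iodide 8, which binds the alkyne of the slowly added ynone 5 as a pi acid; the hydrogen-bonded phenol oxygen, assisted by K3PO4, attacks the beta alkyne carbon anti to the metal and leaves palladium on the alpha carbon in diorganopalladium 9, from which C–C reductive elimination forges C3–C8'' and returns zerovalent palladium. The closest known reaction type is the Cacchi heteroannulative coupling of o-alkynylphenols and o-alkynylanilides with aryl halides to 2,3-disubstituted benzofurans and indoles, and the electrophile-triggered counterpart on this ynone class is the iodine monochloride cyclization of o-alkoxyaryl ynones to 3-iodochromones. Pyranone ring C of unit 1 closes in the 6-endo-dig mode by formation of the O1–C2 bond. No stereocentre is formed, and the new C3–C8'' axis has no assigned configuration in the target. The step needs 6-endo rather than 5-exo closure, which the conjugate polarization of the ynone secures by making the beta carbon the electrophilic terminus, and aryl capture rather than proton capture, which is secured by keeping 5 dilute relative to 8 through slow addition, by a weak heterogeneous base, and by the bulky electron-rich biaryl phosphine that speeds reductive elimination between two doubly flanked carbons; the coupling site on unit 2 is fixed by the iodide. Any 5 that cyclizes without coupling becomes flavone 6, which is returned to step 4.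

Step 6
Reactants: 10 3,8''-biapigenin hexamethyl ether
Product: 11 3,8''-biapigenin (3,8'-biapigenin)
Conditions: BBr3 (20 equiv, 1 M in CH2Cl2), CH2Cl2, −78 °C to rt; then ice-water
Reagents that add atoms: none
Why: Lewis-acid cleavage of aryl methyl ethers with BBr3, in which each ether oxygen binds boron and bromide removes the methyl group by SN2 (the 5-methoxy groups peri to the carbonyls first), the low temperature limiting the acid-driven Wessely–Moser ring opening and reclosure that would shift the interflavone bond from C8'' to C6''.

**Compound list**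

1 | 2-hydroxy-4,6-dimethoxybenzaldehyde | O=Cc1c(O)cc(OC)cc1OC | starting material
2 | 4-ethynylanisole (1-ethynyl-4-methoxybenzene) | C#Cc1ccc(OC)cc1 | starting material
3 | lithium (4-methoxyphenyl)acetylide | [Li]C#Cc1ccc(OC)cc1 | intermediate
4 | rac-1-(2-hydroxy-4,6-dimethoxyphenyl)-3-(4-methoxyphenyl)prop-2-yn-1-ol | COc1ccc(cc1)C#CC(O)c1c(O)cc(OC)cc1OC | intermediate
5 | 1-(2-hydroxy-4,6-dimethoxyphenyl)-3-(4-methoxyphenyl)prop-2-yn-1-one | COc1ccc(cc1)C#CC(=O)c1c(O)cc(OC)cc1OC | intermediate
6 | 5,7-dimethoxy-2-(4-methoxyphenyl)-4H-chromen-4-one (5,7,4'-trimethoxyflavone) | COc1ccc(cc1)-c1cc(=O)c2c(OC)cc(OC)cc2o1 | intermediate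
7 | 8-iodo-5,7-dimethoxy-2-(4-methoxyphenyl)-4H-chromen-4-one (8-iodo-5,7,4'-trimethoxyflavone) | COc1ccc(cc1)-c1cc(=O)c2c(OC)cc(OC)c(I)c2o1 | intermediate
8 | (5,7,4'-trimethoxyflavon-8-yl)palladium iodide SPhos complex, divalent palladium, drawn charge-separated at P and Pd | COc1ccc(cc1)-c1cc(=O)c2c(OC)cc(OC)c([Pd-](I)[P+](C3CCCCC3)(C3CCCCC3)c3ccccc3-c3c(OC)cccc3OC)c2o1 | intermediate
9 | (5,7,4'-trimethoxyflavon-3-yl)(5,7,4'-trimethoxyflavon-8-yl)palladium SPhos complex, divalent palladium, drawn charge-separated at P and Pd | O=c1c([Pd-](c2c(OC)cc(OC)c3c(=O)cc(-c4ccc(OC)cc4)oc23)[P+](C2CCCCC2)(C2CCCCC2)c2ccccc2-c2c(OC)cccc2OC)c(-c2ccc(OC)cc2)oc2cc(OC)cc(OC)c12 | intermediate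
10 | 3,8''-biapigenin hexamethyl ether (5,7,4',5'',7'',4'''-hexamethoxy-3,8''-biflavone) | O=c1c(-c2c(OC)cc(OC)c3c(=O)cc(-c4ccc(OC)cc4)oc23)c(-c2ccc(OC)cc2)oc2cc(OC)cc(OC)c12 | intermediate
11 | 3,8''-biapigenin (3,8'-biapigenin) | O=c1c(-c2c(O)cc(O)c3c(=O)cc(-c4ccc(O)cc4)oc23)c(-c2ccc(O)cc2)oc2cc(O)cc(O)c12 | target

**Step count**

Total steps: 6. Longest linear sequence: 6 steps (1 → 4 → 5 → 6 → 7 → 10 → 11). Ynone 5 enters twice, once as the precursor of iodide 7 and once as the coupling partner in step 5.

**Steps most likely to fail**

Step 5 (proposed new method). The arylpalladium intermediate may not intercept the ynone before palladium-free, base-mediated ring closure consumes it, so that the ring closes with proton capture instead of aryl capture. Reductive elimination between the two doubly flanked carbons may also be slow enough for hydrodeiodination to take over. The fallback joins two preformed flavones by known cross-coupling and sets out from flavone 6 and iodide 7. Flavone 6 would be lithiated at C3 with commercial LDA in THF at −78 °C and quenched with I2 to give 3-iodo-5,7,4'-trimethoxyflavone F1. Iodide 7 would be converted by Miyaura borylation (B2pin2, PdCl2(dppf), KOAc, 1,4-dioxane, 90 °C) into 5,7,4'-trimethoxyflavone-8-boronic acid pinacol ester F2. Suzuki–Miyaura coupling of F1 with F2 (Pd(OAc)2, SPhos, K3PO4, toluene/water, 100 °C) should then give the hexamethyl ether, and the fallback returns to the route at compound 10.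

Step 6. Cleavage of the four methyl ethers that are not chelated to a carbonyl may stop part-way, partially demethylated boron complexes may precipitate, and prolonged acid exposure may open and reclose ring C of unit 2 with migration of the interflavone bond. The fallback separates the task into a chelation-controlled stage and a basic, nucleophilic stage and sets out from compound 10. BCl3 in CH2Cl2 at −78 to 0 °C should remove only the two methyl groups peri to the carbonyls and give 5,5''-dihydroxy-7,4',7'',4'''-tetramethoxy-3,8''-biflavone F3. Sodium ethanethiolate in DMF at 130 °C should then remove the remaining four methyl groups by SN2 attack at carbon under conditions that cannot trigger the acid-driven isomerization. The fallback returns to the route at compound 11.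

Step 1. The carbinol may be lost through ionization of its benzylic C–O bond to an ortho-quinone methide and oligomerization during quench and concentration, and addition to the aldehyde may be sluggish once the phenol is a lithium phenoxide. The fallback masks the phenol during the two labile stages and sets out from compound 1. Aldehyde 1 would be protected with chloromethyl methyl ether and NaH in DMF at 0 °C to give 2,4-dimethoxy-6-(methoxymethoxy)benzaldehyde F4. Addition of acetylide 3 in THF at −78 °C should give rac-1-[2,4-dimethoxy-6-(methoxymethoxy)phenyl]-3-(4-methoxyphenyl)prop-2-yn-1-ol F5, which can no longer form a quinone methide. MnO2 in CH2Cl2 should oxidize F5 to 1-[2,4-dimethoxy-6-(methoxymethoxy)phenyl]-3-(4-methoxyphenyl)prop-2-yn-1-one F6. Brief treatment of F6 with CF3CO2H in CH2Cl2 at 0 °C, followed by aqueous work-up, should remove the acetal, whose cleavage is assisted by the neighbouring carbonyl. The fallback returns to the route at compound 5; any material that cyclizes during deprotection becomes flavone 6 and is still usable in step 4.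

**Further compounds**

F1 | step 5 | 3-iodo-5,7-dimethoxy-2-(4-methoxyphenyl)-4H-chromen-4-one (3-iodo-5,7,4'-trimethoxyflavone) | COc1ccc(cc1)-c1oc2cc(OC)cc(OC)c2c(=O)c1I
F2 | step 5 | 5,7-dimethoxy-2-(4-methoxyphenyl)-8-(4,4,5,5-tetramethyl-1,3,2-dioxaborolan-2-yl)-4H-chromen-4-one | COc1ccc(cc1)-c1cc(=O)c2c(OC)cc(OC)c(B3OC(C)(C)C(C)(C)O3)c2o1
F3 | step 6 | 5,5''-dihydroxy-7,4',7'',4'''-tetramethoxy-3,8''-biflavone | O=c1c(-c2c(OC)cc(O)c3c(=O)cc(-c4ccc(OC)cc4)oc23)c(-c2ccc(OC)cc2)oc2cc(OC)cc(O)c12
F4 | step 1 | 2,4-dimethoxy-6-(methoxymethoxy)benzaldehyde | O=Cc1c(OCOC)cc(OC)cc1OC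
F5 | step 1 | rac-1-[2,4-dimethoxy-6-(methoxymethoxy)phenyl]-3-(4-methoxyphenyl)prop-2-yn-1-ol | COc1ccc(cc1)C#CC(O)c1c(OCOC)cc(OC)cc1OC
F6 | step 1 | 1-[2,4-dimethoxy-6-(methoxymethoxy)phenyl]-3-(4-methoxyphenyl)prop-2-yn-1-one | COc1ccc(cc1)C#CC(=O)c1c(OCOC)cc(OC)cc1OC
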